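**Plan**

Labels: C1 = carbinol carbon (OH, acetyl); C2=C3 = dimethylated alkene; C4 = ring ketone; C5 = spiro carbon; C6, C7 = oxolane CH2 groups; C8 = oxolane carbon with CH3 and the C16 chain; O9 = oxolane oxygen.
Enabling feature: in the oxolane C5–C6–C7–C8–O9, the fully substituted ether carbon C8 lies three carbons from the oxygen-bearing spiro carbon C5. The unit C6–C7=C8(CH3)(C16H33) is the head of a phytyl group, so a C5 hydroxyl can close the ring onto a C7–C8 epoxide.
Retrosynthetic cuts, in order: C4=O back to C4H2; the C1–acetyl bond; C7–H back to C7–OH; C8–O9 (key cut, giving a C5 carbinol and a 7,8-epoxide); C5–OH; C5–C6 (phytyl bromide plus 2,3-dimethylcyclopentenone, whose carbonyl carbon is the future C1).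
Forward order: the carbocycle is bought, the chain is joined at C5, C5 is hydroxylated, the alkene is epoxidised, the oxolane is closed and C7 is deoxygenated. Only then is C1 acetylated by carbonyl addition and C4 oxidised.
Stereochemistry: both chain centres come from natural phytol. C5 comes from a camphor-derived oxaziridine. C8 comes from the Shi epoxide (8R) by inversion to 8S. C1 comes from chelation-guided addition to the rigid spiro ketone, syn to O9.
Closing the oxolane while C1 is still a carbonyl carbon leaves C5–OH as the only hydroxyl, so the route needs no protecting group.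

Key step: step 5

Assumption: the (−) antipode of the dichlorocamphor oxaziridine is taken to give 5S, by analogy with sodium enolates of 2-alkyl-1-tetralones. If the sense proves opposite, the (+) antipode is used and nothing else changes.
Remark: C5 is never touched after step 3. Its descriptor alternates (S in 7, R in 8–10, S in 11, 15 and 16, R in 18) only because substituent priorities change. "Phytyl" means (2E,7R,11R)-3,7,11,15-tetramethylhexadec-2-en-1-yl.

**Step 1**
Reactants: 1 natural phytol
Product: 2 (2E,7R,11R)-phytyl bromide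
Conditions: PBr3 (0.4 equiv), Et2O, 0 °C
Reagents that add atoms: phosphorus tribromide, BrP(Br)Br
Why: Conversion of a primary allylic alcohol into the bromide with PBr3 (SN2 displacement of the phosphite ester) is the standard preparation of phytyl bromide and should leave the E alkene and the two chain stereocentres untouched.

**Step 2**
Reactants: 3 2,3-dimethylcyclopent-2-en-1-one; 2 (2E,7R,11R)-phytyl bromide
Product: 5 2,3-dimethyl-5-phytylcyclopent-2-en-1-one (both C5 epimers), via lithium alpha-prime enolate 4 (not isolated)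
Conditions: LiN(i-Pr)2, THF, −78 °C; then 2, DMPU, −78 to −20 °C
Reagents that add atoms: none
Why: Kinetic alpha-prime deprotonation of the cyclopentenone and SN2 alkylation of the cross-conjugated enolate with a primary allylic bromide (enolate alkylation) forms C5–C6; the new C5 centre arises without control, which does not matter because step 3 planarises it.

**Step 3**
Reactants: 5 2,3-dimethyl-5-phytylcyclopent-2-en-1-one
Product: 7 (5S)-5-hydroxy-2,3-dimethyl-5-phytylcyclopent-2-en-1-one, via tetrasubstituted sodium enolate 6 (not isolated)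
Conditions: NaN(SiMe3)2, THF, −78 °C; (−)-[(8,8-dichlorocamphoryl)sulfonyl]oxaziridine, −78 °C; AcOH quench
Reagents that add atoms: (−)-[(8,8-dichlorocamphoryl)sulfonyl]oxaziridine, CC1(C)[C@H]2CC[C@@]13CS(=O)(=O)N4O[C@]34C2(Cl)Cl
Why: Davis asymmetric enolate hydroxylation: the cyclic tetrasubstituted enolate has a single geometry and the camphor skeleton of the oxaziridine lets only one enolate face reach the transferable oxygen, so C5 is set as S under reagent control, and any C5 epimer becomes a separable diastereomer once C7 and C8 are in place.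

**Step 4**
Reactants: 7 (5S)-5-hydroxy-2,3-dimethyl-5-phytylcyclopent-2-en-1-one
Product: 8 (5R)-5-hydroxy-2,3-dimethyl-5-{[(2R,3R)-3-methyl-3-((4R,8R)-4,8,12-trimethyltridecyl)oxiran-2-yl]methyl}cyclopent-2-en-1-one (7R,8R epoxide in the labels above)
Conditions: D-fructose-derived Shi ketone (30 mol %), KHSO5 (as 2KHSO5·KHSO4·K2SO4), K2CO3, Bu4NHSO4 (cat.), MeCN–dimethoxymethane / aq. Na2B4O7–Na2EDTA buffer, 0 °C
Reagents that add atoms: potassium peroxymonosulfate, [K+].[O-]S(=O)(=O)OO
Why: Shi epoxidation: the dioxirane formed from the D-fructose-derived ketone meets E-trisubstituted alkenes in a spiro transition state and should give the 7R,8R epoxide under reagent control, free hydroxyl groups are tolerated, and the electron-poor tetrasubstituted enone alkene does not react with the electrophilic oxidant.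

**Step 5**
Reactants: 8 the (5R,7R,8R)-epoxy carbinol
Product: 9 (2S,3R,5R)-3-hydroxy-2,7,8-trimethyl-2-[(4R,8R)-4,8,12-trimethyltridecyl]-1-oxaspiro[4.4]non-7-en-6-one (C8 S, C7 R carbinol, ketone at the future C1)
Conditions: (±)-camphor-10-sulfonic acid (10 mol %), CH2Cl2, −20 to 0 °C
Reagents that add atoms: none
Why: The sulfonic acid activates the epoxide oxygen, the C8–O bond lengthens because the tertiary carbon carries the developing charge best, and the C5 hydroxyl, held three atoms away, attacks C8 from the rear in a loose SN2 event that forms C8–O9. The closest known reaction type is the acid-promoted endo-selective cyclisation of trisubstituted 3,4-epoxy alcohols to 2,2-disubstituted oxolan-3-ols, which runs with inversion. The one ring closed is the oxolane, in the 5-endo-tet mode, the 4-exo alternative at C7 being penalised by oxetane strain and by the lack of charge at the secondary carbon. C8 is the new stereocentre and its S configuration is the inverse of the R centre written into 8 by the Shi ketone, independent of C5, whereas C7 keeps its C–O bond and R configuration and is erased in step 7. The step needs site selectivity (C8 over C7), fidelity (no free cation, hence a catalytic weak acid, an apolar solvent and low temperature) and a single nucleophile, the last being secured because C1 is still a carbonyl carbon and 8 has only one hydroxyl. The conjugated ketone oxygen is the poorer nucleophile and would have to build a six-membered oxocarbenium ion, so it should not compete.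

**Step 6**
Reactants: 9 the C7-hydroxy spiro enone
Product: 10 O-[(2S,3R,5R)-2,7,8-trimethyl-6-oxo-2-((4R,8R)-4,8,12-trimethyltridecyl)-1-oxaspiro[4.4]non-7-en-3-yl] imidazole-1-carbothioate
Conditions: 1,1'-thiocarbonyldiimidazole, DMAP (cat.), 1,2-dichloroethane, 70 °C
Reagents that add atoms: 1,1'-thiocarbonyldiimidazole, S=C(n1ccnc1)n1ccnc1
Why: Thioacylation of the only hydroxyl with thiocarbonyldiimidazole is the first half of the Barton–McCombie deoxygenation and is chosen over xanthate formation because it needs no strong base, which the gamma-acidic enone would not stand.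

**Step 7**
Reactants: 10 the C7 imidazolyl thiocarbonate
Product: 11 (2S,5S)-2,7,8-trimethyl-2-[(4R,8R)-4,8,12-trimethyltridecyl]-1-oxaspiro[4.4]non-7-en-6-one
Conditions: Bu3SnH, AIBN (cat.), toluene, 90 °C
Reagents that add atoms: none
Why: Barton–McCombie radical deoxygenation: the stannyl radical adds to sulfur, the secondary C7 radical is released and is quenched by Bu3SnH faster than it can fragment, so the auxiliary C7 centre disappears while C5 and C8 keep their configuration.

**Step 8**
Reactants: 11 the spiro enone; 12 ethyl vinyl ether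
Product: 16 1-[(2S,5S,6S)-6-hydroxy-2,7,8-trimethyl-2-((4R,8R)-4,8,12-trimethyltridecyl)-1-oxaspiro[4.4]non-7-en-6-yl]ethan-1-one, via 1-ethoxyvinyllithium 13 (not isolated), via 1-ethoxyvinylcerium dichloride 14 (not isolated), via enol ether carbinol 15 (not isolated)
Conditions: 12, t-BuLi, THF, −78 to 0 °C; CeCl3, −78 °C; 11, −78 °C; then 1 M HCl, THF, 0 °C
Reagents that add atoms: ethyl vinyl ether (12), C=COCC; water, O
Why: 1,2-Addition of an acyl anion equivalent (lithiated ethyl vinyl ether, used as the weakly basic organocerium reagent to suppress gamma-deprotonation) to the enone carbonyl followed by enol ether hydrolysis; the metal bridges the carbonyl oxygen and O9 while C6H2 shields the other face of the flat ring (chelation control reinforced by sterics), so carbon enters syn to O9 and C1 is set as S with its hydroxyl trans to O9.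

**Step 9**
Reactants: 16 the C1 acetyl carbinol with C4H2
Product: 18 alpha-tocospiro A, via C4 tert-butyl peroxide 17 (not isolated)
Conditions: Rh2(caprolactamate)4 (1 mol %), t-BuOOH (70% aq.), 1,2-dichloroethane, 40 °C
Reagents that add atoms: tert-butyl hydroperoxide, CC(C)(C)OO
Why: Radical allylic C–H oxidation with t-BuOOH under dirhodium caprolactamate catalysis: C4 is the only ring methylene next to the alkene and has the weakest C–H bonds, the allyl radical is trapped at secondary C4 and not at tertiary C2, the mixed peroxide collapses to the enone, the tertiary C1 carbinol and the hydrogen-free ether carbons C5 and C8 cannot be oxidised, and no stereocentre is touched.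

**Compound list**

1 | natural phytol, (2E,7R,11R)-3,7,11,15-tetramethylhexadec-2-en-1-ol | OC/C=C(\C)CCC[C@H](C)CCC[C@H](C)CCCC(C)C | starting material
2 | (2E,7R,11R)-phytyl bromide | BrC/C=C(\C)CCC[C@H](C)CCC[C@H](C)CCCC(C)C | intermediate
3 | 2,3-dimethylcyclopent-2-en-1-one | CC1=C(C)C(=O)CC1 | starting material
4 | lithium alpha-prime (cross-conjugated) enolate of 3 | [Li]OC1=CCC(C)=C1C | intermediate
5 | 2,3-dimethyl-5-phytylcyclopent-2-en-1-one, C5 unassigned | O=C1C(C)=C(C)CC1C/C=C(\C)CCC[C@H](C)CCC[C@H](C)CCCC(C)C | intermediate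
6 | tetrasubstituted sodium enolate of 5 | [Na]OC1=C(C/C=C(\C)CCC[C@H](C)CCC[C@H](C)CCCC(C)C)CC(C)=C1C | intermediate
7 | (5S)-5-hydroxy-2,3-dimethyl-5-phytylcyclopent-2-en-1-one | O=C1C(C)=C(C)C[C@@]1(O)C/C=C(\C)CCC[C@H](C)CCC[C@H](C)CCCC(C)C | intermediate
8 | (5R)-5-hydroxy-2,3-dimethyl-5-{[(2R,3R)-3-methyl-3-((4R,8R)-4,8,12-trimethyltridecyl)oxiran-2-yl]methyl}cyclopent-2-en-1-one | O=C1C(C)=C(C)C[C@@]1(O)C[C@H]2O[C@]2(C)CCC[C@H](C)CCC[C@H](C)CCCC(C)C | intermediate
9 | (2S,3R,5R)-3-hydroxy-2,7,8-trimethyl-2-[(4R,8R)-4,8,12-trimethyltridecyl]-1-oxaspiro[4.4]non-7-en-6-one | O=C1C(C)=C(C)C[C@@]12C[C@@H](O)[C@](C)(CCC[C@H](C)CCC[C@H](C)CCCC(C)C)O2 | intermediate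
10 | imidazole-1-carbothioate (O-ester) of 9 at C7 | O=C1C(C)=C(C)C[C@@]12C[C@@H](OC(=S)n3ccnc3)[C@](C)(CCC[C@H](C)CCC[C@H](C)CCCC(C)C)O2 | intermediate
11 | (2S,5S)-2,7,8-trimethyl-2-[(4R,8R)-4,8,12-trimethyltridecyl]-1-oxaspiro[4.4]non-7-en-6-one | O=C1C(C)=C(C)C[C@@]12CC[C@](C)(CCC[C@H](C)CCC[C@H](C)CCCC(C)C)O2 | intermediate
12 | ethyl vinyl ether | C=COCC | starting material
13 | 1-ethoxyvinyllithium | [Li]C(=C)OCC | intermediate
14 | 1-ethoxyvinylcerium dichloride | C=C(OCC)[Ce](Cl)Cl | intermediate
15 | (2S,5S,6R)-6-(1-ethoxyethenyl)-2,7,8-trimethyl-2-[(4R,8R)-4,8,12-trimethyltridecyl]-1-oxaspiro[4.4]non-7-en-6-ol | C=C(OCC)[C@]1(O)C(C)=C(C)C[C@@]12CC[C@](C)(CCC[C@H](C)CCC[C@H](C)CCCC(C)C)O2 | intermediate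
16 | 1-[(2S,5S,6S)-6-hydroxy-2,7,8-trimethyl-2-((4R,8R)-4,8,12-trimethyltridecyl)-1-oxaspiro[4.4]non-7-en-6-yl]ethan-1-one | CC(=O)[C@]1(O)C(C)=C(C)C[C@@]12CC[C@](C)(CCC[C@H](C)CCC[C@H](C)CCCC(C)C)O2 | intermediate
17 | C4 tert-butylperoxy derivative of 16, C4 unassigned | CC(=O)[C@]1(O)C(C)=C(C)C(OOC(C)(C)C)[C@@]12CC[C@](C)(CCC[C@H](C)CCC[C@H](C)CCCC(C)C)O2 | intermediate
18 | alpha-tocospiro A, (2S,5R,9S)-9-acetyl-9-hydroxy-2,7,8-trimethyl-2-[(4R,8R)-4,8,12-trimethyltridecyl]-1-oxaspiro[4.4]non-7-en-6-one | CC(=O)[C@]1(O)C(C)=C(C)C(=O)[C@@]12CC[C@](C)(CCC[C@H](C)CCC[C@H](C)CCCC(C)C)O2 | target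

Total step count: 9. Longest linear sequence: 9 steps (1 to 18).

**Steps most likely to fail**

**Step 9.** Hydrogen abstraction may drift from the neopentyl C4 methylene to the two vinylic methyl groups. Peroxyl radicals may also add to the electron-rich tetrasubstituted alkene.

The fallback brings the C4 oxygen in at the enone stage. It sets out from 11 and comes back at 18.
- Soft enolisation of 11 (TBSOTf, Et3N, CH2Cl2) should give the endocyclic silyloxycyclopentadiene F1.
- Vinylogous Rubottom oxidation of its terminal C3=C4 bond with dimethyldioxirane should give the C4-hydroxy enone F2. Either C4 epimer serves, because this centre is oxidised away later.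
- Silylation (TBSOTf, 2,6-lutidine) gives the C4 silyl ether F3.
- Addition of 14 under the conditions of step 8 gives the enol ether carbinol F4, which dilute HCl hydrolyses to the acetyl carbinol silyl ether F5.
- Bu4NF releases the C1,C4-diol F6.
- MnO2 oxidises only the secondary allylic C4 alcohol, giving 18.

**Step 5.** The C8–O bond may ionise before the hydroxyl arrives. That would cost fidelity of inversion and open the way to hydride shift, elimination, or capture of the activated epoxide by the ketone oxygen.

The fallback keeps the C8–O9 closure but replaces the protonated epoxide by a tighter iodonium ion under buffered, non-acidic conditions. It sets out from 7 and comes back at 11.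
- 5-endo-trig iodoetherification (I2, NaHCO3, MeCN, 0 °C) adds iodine to C7 and O9 to C8 in anti fashion across the E alkene, giving the C7 iodo spiro ether F7.
- Reduction with Bu3SnH and AIBN removes the iodine and gives 11.
- Face selection would then rest on C5 rather than on a reagent, and any minor isomer would be removed by chromatography.

**Step 3.** The oxaziridine may discriminate poorly between the faces of the flat five-membered dienolate.

The fallback gives up reagent control at C5 and uses the epoxide centres as a resolving handle. It sets out from 5 and comes back at 8.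
- The sodium enolate 6 is oxidised with racemic 3-phenyl-2-(phenylsulfonyl)oxaziridine, giving 7 together with its C5 epimer, the (5R)-hydroxy enone F8.
- Epoxidation of the pair as in step 4 gives 8 and the (5S)-epoxy carbinol F9.
- These two differ in the close C5/C7 relationship and should separate on silica. Pure 8 then enters step 5.

**Further compounds**

F1 | step 9 | tert-butyldimethylsilyl dienol ether of 11 (C1–OTBS, C1=C2 and C3=C4) | CC(C)(C)[Si](C)(C)OC1=C(C)C(C)=C[C@@]12CC[C@](C)(CCC[C@H](C)CCC[C@H](C)CCCC(C)C)O2
F2 | step 9 | C4-hydroxy derivative of 11, C4 unassigned | O=C1C(C)=C(C)C(O)[C@@]12CC[C@](C)(CCC[C@H](C)CCC[C@H](C)CCCC(C)C)O2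
F3 | step 9 | C4 tert-butyldimethylsilyl ether of F2 | O=C1C(C)=C(C)C(O[Si](C)(C)C(C)(C)C)[C@@]12CC[C@](C)(CCC[C@H](C)CCC[C@H](C)CCCC(C)C)O2
F4 | step 9 | C1 1-ethoxyvinyl carbinol from F3 | C=C(OCC)[C@]1(O)C(C)=C(C)C(O[Si](C)(C)C(C)(C)C)[C@@]12CC[C@](C)(CCC[C@H](C)CCC[C@H](C)CCCC(C)C)O2
F5 | step 9 | C1 acetyl carbinol with C4 silyl ether | CC(=O)[C@]1(O)C(C)=C(C)C(O[Si](C)(C)C(C)(C)C)[C@@]12CC[C@](C)(CCC[C@H](C)CCC[C@H](C)CCCC(C)C)O2
F6 | step 9 | C1,C4-diol (C4-dihydro alpha-tocospiro A) | CC(=O)[C@]1(O)C(C)=C(C)C(O)[C@@]12CC[C@](C)(CCC[C@H](C)CCC[C@H](C)CCCC(C)C)O2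
F7 | step 5 | (2S,3R,5R)-3-iodo analogue of 9 | O=C1C(C)=C(C)C[C@@]12C[C@@H](I)[C@](C)(CCC[C@H](C)CCC[C@H](C)CCCC(C)C)O2
F8 | step 3 | (5R)-5-hydroxy-2,3-dimethyl-5-phytylcyclopent-2-en-1-one | O=C1C(C)=C(C)C[C@]1(O)C/C=C(\C)CCC[C@H](C)CCC[C@H](C)CCCC(C)C
F9 | step 3 | C5 epimer of 8 (5S, 7R,8R epoxide) | O=C1C(C)=C(C)C[C@]1(O)C[C@H]2O[C@]2(C)CCC[C@H](C)CCC[C@H](C)CCCC(C)C
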